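**Plan**
- Retrosynthesis: the ester C3–O bond is cut first (invertive esterification of a cis-3-ol with the Z side-chain acid). Next come the ring bond C2–C3 together with the isopropenyl C–CH3 bond, then the ether O–CH2 bond and the aryl–acetyl bond.
- Enabling feature: C2 of the dihydrofuran ring bears O1 and the isopropenyl group and is bonded to the carbinol carbon C3. That pattern remains when the oxygen-bearing terminus of an aryl allenyl ether adds to an ortho formyl group and a methyl group ends up on the central allene carbon.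
- Forward: the benzene ring is dressed first (silyl ether, acetyl group by Stille coupling, propargyl ether, allenyl ether). The dihydrofuran ring closes in step 6, the acid (four steps from crotonaldehyde) is joined in step 11, and desilylation ends the route.
- Stereochemistry: C2 and C3 are set together in step 6, the absolute sense by the chiral ligand on nickel and the cis relation by the metallacycle. The Mitsunobu reaction inverts C3 to give the trans (2R,3S) ester. The Z alkene comes from (Z)-2-bromobut-2-enal through retentive Br–Li exchange and carboxylation.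

Key step: step 6

Remark: 5-bromo-2,4-dihydroxybenzaldehyde is taken as a catalogue compound (otherwise one step from 2,4-dihydroxybenzaldehyde with Br2 in AcOH); the ligand enantiomer that gives the 3R carbinol in step 6 has to be fixed by screening.

**Route**

Step 1
Reactants: 1 5-bromo-2,4-dihydroxybenzaldehyde
Product: 2 5-bromo-2-hydroxy-4-[(triisopropylsilyl)oxy]benzaldehyde
Conditions: TIPSCl (1.05 equiv), imidazole, CH2Cl2, 0 °C
Reagents that add atoms: chlorotri(propan-2-yl)silane (TIPSCl), CC(C)[Si](Cl)(C(C)C)C(C)C
Why: Selective O-silylation, because the 4-OH is the free and more acidic phenol whereas the 2-OH is held in a hydrogen bond to the formyl group and should stay untouched at 0 °C.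

Step 2
Reactants: 2 5-bromo-2-hydroxy-4-[(triisopropylsilyl)oxy]benzaldehyde; 3 tributyl(1-ethoxyethenyl)stannane
Product: 5 5-acetyl-2-hydroxy-4-[(triisopropylsilyl)oxy]benzaldehyde, via enol ether 4 (not isolated)
Conditions: Pd(PPh3)4 (5 mol%), toluene, 100 °C; then 1 M aq. HCl, THF, rt
Reagents that add atoms: tributyl(1-ethoxyethenyl)stannane 3, CCCC[Sn](CCCC)(CCCC)C(=C)OCC; water, O
Why: Migita–Kosugi–Stille coupling of the aryl bromide with the 1-ethoxyvinylstannane as an acetyl equivalent, followed by acid hydrolysis of enol ether 4, which the free phenol, the aldehyde and the aryl silyl ether should all tolerate.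

Step 3
Reactants: 5 5-acetyl-2-hydroxy-4-[(triisopropylsilyl)oxy]benzaldehyde; 6 prop-2-yn-1-ol
Product: 7 5-acetyl-2-(prop-2-yn-1-yloxy)-4-[(triisopropylsilyl)oxy]benzaldehyde
Conditions: PPh3, DIAD, THF, 0 °C → rt
Reagents that add atoms: prop-2-yn-1-ol 6, C#CCO
Why: Mitsunobu etherification of the only free, acidic phenol with a primary propargylic alcohol under neutral conditions, chosen over base-mediated alkylation so that the aryl silyl ether never meets phenoxide or carbonate.

Step 4
Reactants: 7 5-acetyl-2-(prop-2-yn-1-yloxy)-4-[(triisopropylsilyl)oxy]benzaldehyde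
Product: 8 1-[5-(dimethoxymethyl)-4-(prop-2-yn-1-yloxy)-2-[(triisopropylsilyl)oxy]phenyl]ethan-1-one
Conditions: HC(OMe)3, MeOH, PPTS (cat.), rt; Et3N quench
Reagents that add atoms: trimethyl orthoformate, COC(OC)OC; methanol, CO
Why: Acid-catalysed acetalisation, selective for the aldehyde over the hindered and electron-rich aryl ketone, masks the formyl group so that the base of step 5 cannot start a Claisen–Schmidt condensation between acetyl and formyl groups, and any ketal formed at the acetyl group would be cleaved again in the hydrolysis of step 5.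

Step 5
Reactants: 8 1-[5-(dimethoxymethyl)-4-(prop-2-yn-1-yloxy)-2-[(triisopropylsilyl)oxy]phenyl]ethan-1-one
Product: 10 5-acetyl-2-(propa-1,2-dien-1-yloxy)-4-[(triisopropylsilyl)oxy]benzaldehyde, via allenyl ether acetal 9 (not isolated)
Conditions: t-BuOK (0.3 equiv), THF, 0 °C; then PPTS (cat.), acetone–H2O, rt
Reagents that add atoms: water, O
Why: Base-catalysed propargyl-to-allenyl prototropic isomerisation of an aryl propargyl ether, followed by mild hydrolysis in which the electron-rich benzaldehyde dimethyl acetal should cleave far faster than the aryl allenyl ether, whose oxygen lone pair is drawn into the ring by the para acetyl group.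

Step 6
Reactants: 10 5-acetyl-2-(propa-1,2-dien-1-yloxy)-4-[(triisopropylsilyl)oxy]benzaldehyde; 11 dimethylzinc
Product: 13 1-[(2R,3R)-3-hydroxy-2-(prop-1-en-2-yl)-6-[(triisopropylsilyl)oxy]-2,3-dihydro-1-benzofuran-5-yl]ethan-1-one, via methylzinc alkoxide 12 (not isolated)
Conditions: Ni(cod)2 (10 mol%), chiral spirobiindane phosphoramidite (SIPHOS type, 12 mol%), Me2Zn (3 equiv), toluene, 0 °C → rt; then pH 7 aqueous buffer
Reagents that add atoms: dimethylzinc 11, C[Zn]C
Why: Proposed new method: zerovalent nickel bearing the chiral phosphoramidite should bind the formyl group and the proximal, oxygen-substituted C=C of the allene and undergo oxidative cyclisation to a cis-fused oxanickelacycle in which C2–C3 already exists and nickel sits on the former central allene carbon; methyl transfer from Me2Zn to nickel and C–C reductive elimination then complete the isopropenyl group and release methylzinc alkoxide 12. The closest known reaction type is the cis-selective nickel-catalysed alkylative cyclisation of carbon-tethered allenyl aldehydes with organozinc reagents, together with the enantioselective nickel/phosphoramidite alkylative coupling of alkynes, aldehydes and Me2Zn; new here are the aryloxy-substituted allene and ligand control of absolute configuration. The dihydrofuran ring closes in a 5-exo-trig sense, the formyl carbon bonding to the oxygen-bearing allene terminus while the remaining C=C stays exocyclic. C3 is set by the aldehyde face that the ligand exposes during oxidative cyclisation, and C2 follows from the cis ring fusion of the metallacycle, so OH and isopropenyl should be cis and (2R,3R) with the matching ligand enantiomer. The step needs the aldehyde to react in preference to the aryl ketone and the five-membered ring to form in preference to the six-membered one: only the formyl group is ortho to the allenyl ether, the acetyl group is para to the ether oxygen and cannot reach the allene, the short rigid tether lets only the proximal double bond align with the C=O, and the silylated phenol leaves no acidic proton to protonate Ni–C bonds or consume Me2Zn.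

Step 7
Reactants: 14 (E)-but-2-enal (crotonaldehyde)
Product: 16 (Z)-2-bromobut-2-enal, via 2,3-dibromobutanal 15 (not isolated)
Conditions: Br2, CH2Cl2, −10 °C; then Et3N, 0 °C → rt
Reagents that add atoms: bromine, BrBr
Why: Bromine addition to the enal followed by amine-mediated dehydrobromination (E1cB through the enolate) should give the thermodynamically preferred Z isomer, with CHO trans to the methyl group.

Step 8
Reactants: 16 (Z)-2-bromobut-2-enal
Product: 17 (Z)-2-bromobut-2-en-1-ol
Conditions: NaBH4, CeCl3·7H2O, MeOH, 0 °C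
Reagents that add atoms: none
Why: Luche 1,2-reduction of the enal leaves the C=C bond, the vinyl bromide and the alkene geometry untouched.

Step 9
Reactants: 17 (Z)-2-bromobut-2-en-1-ol
Product: 20 (Z)-2-(hydroxymethyl)but-2-enoic acid, via dilithio alkoxide 18 (not isolated), via dilithium carboxylate 19 (not isolated)
Conditions: t-BuLi (3.1 equiv), Et2O, −78 °C; CO2 (g), −78 °C → rt; then 2 M aq. HCl
Reagents that add atoms: carbon dioxide, O=C=O
Why: Bromine–lithium exchange on the lithium alkoxide and carboxylation of the vinyllithium both proceed with retention at the sp2 carbon, so CO2H takes the place of Br cis to the methyl group and defines the Z acid.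

Step 10
Reactants: 20 (Z)-2-(hydroxymethyl)but-2-enoic acid
Product: 21 (Z)-2-(acetoxymethyl)but-2-enoic acid
Conditions: Ac2O, pyridine, CH2Cl2, 0 °C → rt; then H2O
Reagents that add atoms: acetic anhydride, CC(=O)OC(C)=O
Why: O-acetylation of the primary alcohol with acetic anhydride and pyridine, in which the carboxylate form of the acid is a poor Michael acceptor so the Z geometry should survive, and any mixed anhydride is hydrolysed in the aqueous work-up.

Step 11
Reactants: 13 1-[(2R,3R)-3-hydroxy-2-(prop-1-en-2-yl)-6-[(triisopropylsilyl)oxy]-2,3-dihydro-1-benzofuran-5-yl]ethan-1-one; 21 (Z)-2-(acetoxymethyl)but-2-enoic acid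
Product: 22 (2R,3S)-5-acetyl-2-(prop-1-en-2-yl)-6-[(triisopropylsilyl)oxy]-2,3-dihydro-1-benzofuran-3-yl (2Z)-2-(acetoxymethyl)but-2-enoate
Conditions: PPh3 and DIAD premixed at 0 °C (slight excess of DIAD), then 21, then 13, toluene–THF, −20 → 0 °C
Reagents that add atoms: acid 21, C/C=C(\C(=O)O)COC(C)=O
Why: Mitsunobu esterification, in which the carboxylate of 21 displaces the oxyphosphonium group at benzylic C3 in an SN2 manner from the face anti to the isopropenyl group and so inverts C3 to S (trans ester), while the acid, reacting only as a nucleophile and never as an activated acyl donor, should keep its Z geometry and its allylic acetate.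

Step 12
Reactants: 22 (2R,3S)-5-acetyl-2-(prop-1-en-2-yl)-6-[(triisopropylsilyl)oxy]-2,3-dihydro-1-benzofuran-3-yl (2Z)-2-(acetoxymethyl)but-2-enoate
Product: 23 (2R,3S)-5-acetyl-6-hydroxy-2-(prop-1-en-2-yl)-2,3-dihydro-1-benzofuran-3-yl (2Z)-2-(acetoxymethyl)but-2-enoate
Conditions: TBAF, AcOH (1.5 equiv per fluoride), THF, 0 °C
Reagents that add atoms: none
Why: Fluoride-mediated cleavage of the aryl silyl ether, buffered with acetic acid so that the liberated phenoxide is protonated at once and cannot expel the para-benzylic C3 carboxylate, should leave both esters, the Z alkene and both stereocentres intact.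

**Compound list**
1 | 5-bromo-2,4-dihydroxybenzaldehyde | O=Cc1cc(Br)c(O)cc1O | starting material
2 | 5-bromo-2-hydroxy-4-[(triisopropylsilyl)oxy]benzaldehyde | O=Cc1cc(Br)c(O[Si](C(C)C)(C(C)C)C(C)C)cc1O | intermediate
3 | tributyl(1-ethoxyethenyl)stannane | CCCC[Sn](CCCC)(CCCC)C(=C)OCC | starting material
4 | 5-(1-ethoxyethenyl)-2-hydroxy-4-[(triisopropylsilyl)oxy]benzaldehyde (enol ether, not isolated) | CCOC(=C)c1cc(C=O)c(O)cc1O[Si](C(C)C)(C(C)C)C(C)C | intermediate
5 | 5-acetyl-2-hydroxy-4-[(triisopropylsilyl)oxy]benzaldehyde | CC(=O)c1cc(C=O)c(O)cc1O[Si](C(C)C)(C(C)C)C(C)C | intermediate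
6 | prop-2-yn-1-ol | C#CCO | starting material
7 | 5-acetyl-2-(prop-2-yn-1-yloxy)-4-[(triisopropylsilyl)oxy]benzaldehyde | C#CCOc1cc(O[Si](C(C)C)(C(C)C)C(C)C)c(C(C)=O)cc1C=O | intermediate
8 | 1-[5-(dimethoxymethyl)-4-(prop-2-yn-1-yloxy)-2-[(triisopropylsilyl)oxy]phenyl]ethan-1-one | C#CCOc1cc(O[Si](C(C)C)(C(C)C)C(C)C)c(C(C)=O)cc1C(OC)OC | intermediate
9 | 1-[5-(dimethoxymethyl)-4-(propa-1,2-dien-1-yloxy)-2-[(triisopropylsilyl)oxy]phenyl]ethan-1-one (allenyl ether acetal, not isolated) | C=C=COc1cc(O[Si](C(C)C)(C(C)C)C(C)C)c(C(C)=O)cc1C(OC)OC | intermediate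
10 | 5-acetyl-2-(propa-1,2-dien-1-yloxy)-4-[(triisopropylsilyl)oxy]benzaldehyde | C=C=COc1cc(O[Si](C(C)C)(C(C)C)C(C)C)c(C(C)=O)cc1C=O | intermediate
11 | dimethylzinc | C[Zn]C | starting material
12 | methylzinc (2R,3R)-5-acetyl-2-(prop-1-en-2-yl)-6-[(triisopropylsilyl)oxy]-2,3-dihydro-1-benzofuran-3-olate (not isolated) | C=C(C)[C@H]1Oc2cc(O[Si](C(C)C)(C(C)C)C(C)C)c(C(C)=O)cc2[C@H]1O[Zn]C | intermediate
13 | 1-[(2R,3R)-3-hydroxy-2-(prop-1-en-2-yl)-6-[(triisopropylsilyl)oxy]-2,3-dihydro-1-benzofuran-5-yl]ethan-1-one (cis) | C=C(C)[C@H]1Oc2cc(O[Si](C(C)C)(C(C)C)C(C)C)c(C(C)=O)cc2[C@H]1O | intermediate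
14 | (E)-but-2-enal (crotonaldehyde) | C/C=C/C=O | starting material
15 | rac-(2R*,3S*)-2,3-dibromobutanal (anti adduct, racemic, one enantiomer drawn, not isolated) | C[C@H](Br)[C@H](Br)C=O | intermediate
16 | (Z)-2-bromobut-2-enal | C/C=C(\Br)C=O | intermediate
17 | (Z)-2-bromobut-2-en-1-ol | C/C=C(\Br)CO | intermediate
18 | lithium (E)-2-lithiobut-2-en-1-olate (not isolated) | C/C=C(\[Li])CO[Li] | intermediate
19 | dilithium (Z)-2-(oxidomethyl)but-2-enoate (not isolated) | C/C=C(\C(=O)[O-])C[O-].[Li+].[Li+] | intermediate
20 | (Z)-2-(hydroxymethyl)but-2-enoic acid | C/C=C(\C(=O)O)CO | intermediate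
21 | (Z)-2-(acetoxymethyl)but-2-enoic acid | C/C=C(\C(=O)O)COC(C)=O | intermediate
22 | (2R,3S)-5-acetyl-2-(prop-1-en-2-yl)-6-[(triisopropylsilyl)oxy]-2,3-dihydro-1-benzofuran-3-yl (2Z)-2-(acetoxymethyl)but-2-enoate (trans) | C=C(C)[C@H]1Oc2cc(O[Si](C(C)C)(C(C)C)C(C)C)c(C(C)=O)cc2[C@@H]1OC(=O)/C(=C\C)COC(C)=O | intermediate
23 | (2R,3S)-5-acetyl-6-hydroxy-2-(prop-1-en-2-yl)-2,3-dihydro-1-benzofuran-3-yl (2Z)-2-(acetoxymethyl)but-2-enoate | C=C(C)[C@H]1Oc2cc(O)c(C(C)=O)cc2[C@@H]1OC(=O)/C(=C\C)COC(C)=O | target

**Count**
Total steps: 12. Longest linear sequence: 8 steps (1 → 23 through steps 1–6, 11 and 12); the acid 21 is made in 4 steps (7–10).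

**Steps most likely to fail**

1. Step 6. The ligand may discriminate poorly between the aldehyde faces, zerovalent nickel may insert into the allenyl C–O bond, or closure may occur at the central allene carbon to give a six-membered ring. Fallback with known chemistry: starting from 10, the cyclisation is run with Ni(cod)2 and Me2Zn in THF at 0 °C without a chiral ligand, the established substrate-controlled cis-selective variant. After aqueous work-up this should give the racemic cis alcohol rac-1-[(2R*,3R*)-3-hydroxy-2-(prop-1-en-2-yl)-6-[(triisopropylsilyl)oxy]-2,3-dihydro-1-benzofuran-5-yl]ethan-1-one F1. Kinetic resolution with immobilised Candida antarctica lipase B and vinyl acetate in MTBE is expected, by analogy with 1-indanol, to acylate the 3S enantiomer to (2S,3S)-5-acetyl-2-(prop-1-en-2-yl)-6-[(triisopropylsilyl)oxy]-2,3-dihydro-1-benzofuran-3-yl acetate F2. The unreacted (2R,3R)-alcohol is separated and is 13, where the route is rejoined.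

2. Step 11. The activated C3 oxygen may be lost by elimination with aromatisation to the 2-isopropenylbenzofuran, ionisation at the electron-rich benzylic carbon may erode the inversion, or free phosphine may attack the allylic acetate of the acid. Fallback: starting from 13, Mitsunobu inversion with the smaller and more acidic chloroacetic acid should give (2R,3S)-5-acetyl-2-(prop-1-en-2-yl)-6-[(triisopropylsilyl)oxy]-2,3-dihydro-1-benzofuran-3-yl chloroacetate F3. Brief methanolysis (K2CO3 cat., MeOH, 0 °C) frees the trans alcohol 1-[(2R,3S)-3-hydroxy-2-(prop-1-en-2-yl)-6-[(triisopropylsilyl)oxy]-2,3-dihydro-1-benzofuran-5-yl]ethan-1-one F4. This is acylated with retention under Yamaguchi conditions by the mixed anhydride (2Z)-2-(acetoxymethyl)but-2-enoic 2,4,6-trichlorobenzoic anhydride F5 (from 21, 2,4,6-trichlorobenzoyl chloride and Et3N; then F4, DMAP, toluene), which returns to the route at 22.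

3. Step 5. The base may remove or shift the silyl group by way of the acetyl enolate, cause ketone self-condensation or over-isomerise the allene to the 1-propynyl ether, and the allenyl ether may hydrolyse during acetal cleavage. Fallback: starting from 8, the silyl group is removed first (TBAF, THF, 0 °C) to give 1-[5-(dimethoxymethyl)-2-hydroxy-4-(prop-2-yn-1-yloxy)phenyl]ethan-1-one F6. Its potassium phenoxide, which suppresses enolisation of the neighbouring acetyl group, is isomerised with t-BuOK (2.3 equiv) in THF to 1-[5-(dimethoxymethyl)-2-hydroxy-4-(propa-1,2-dien-1-yloxy)phenyl]ethan-1-one F7. Hydrolysis with PPTS in aqueous acetone gives 5-acetyl-4-hydroxy-2-(propa-1,2-dien-1-yloxy)benzaldehyde F8, and silylation (TIPSCl, imidazole, CH2Cl2) returns to the route at 10.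

**Further compounds**
F1 | step 6 | rac-1-[(2R*,3R*)-3-hydroxy-2-(prop-1-en-2-yl)-6-[(triisopropylsilyl)oxy]-2,3-dihydro-1-benzofuran-5-yl]ethan-1-one (racemic cis alcohol, one enantiomer drawn) | C=C(C)[C@H]1Oc2cc(O[Si](C(C)C)(C(C)C)C(C)C)c(C(C)=O)cc2[C@H]1O
F2 | step 6 | (2S,3S)-5-acetyl-2-(prop-1-en-2-yl)-6-[(triisopropylsilyl)oxy]-2,3-dihydro-1-benzofuran-3-yl acetate | C=C(C)[C@@H]1Oc2cc(O[Si](C(C)C)(C(C)C)C(C)C)c(C(C)=O)cc2[C@@H]1OC(C)=O
F3 | step 11 | (2R,3S)-5-acetyl-2-(prop-1-en-2-yl)-6-[(triisopropylsilyl)oxy]-2,3-dihydro-1-benzofuran-3-yl chloroacetate | C=C(C)[C@H]1Oc2cc(O[Si](C(C)C)(C(C)C)C(C)C)c(C(C)=O)cc2[C@@H]1OC(=O)CCl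
F4 | step 11 | 1-[(2R,3S)-3-hydroxy-2-(prop-1-en-2-yl)-6-[(triisopropylsilyl)oxy]-2,3-dihydro-1-benzofuran-5-yl]ethan-1-one | C=C(C)[C@H]1Oc2cc(O[Si](C(C)C)(C(C)C)C(C)C)c(C(C)=O)cc2[C@@H]1O
F5 | step 11 | (2Z)-2-(acetoxymethyl)but-2-enoic 2,4,6-trichlorobenzoic anhydride | C/C=C(\C(=O)OC(=O)c1c(Cl)cc(Cl)cc1Cl)COC(C)=O
F6 | step 5 | 1-[5-(dimethoxymethyl)-2-hydroxy-4-(prop-2-yn-1-yloxy)phenyl]ethan-1-one | C#CCOc1cc(O)c(C(C)=O)cc1C(OC)OC
F7 | step 5 | 1-[5-(dimethoxymethyl)-2-hydroxy-4-(propa-1,2-dien-1-yloxy)phenyl]ethan-1-one | C=C=COc1cc(O)c(C(C)=O)cc1C(OC)OC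
F8 | step 5 | 5-acetyl-4-hydroxy-2-(propa-1,2-dien-1-yloxy)benzaldehyde | C=C=COc1cc(O)c(C(C)=O)cc1C=O
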